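**Retrosynthetic overview**

1. The route rests on one feature of target 16: on the cyclohexene ring C1–C6, the oxirane oxygen on quaternary C1 (which also carries C7H2OBz) and the benzoate oxygen on C2 are cis. This is the ipso,ortho cis-diol of benzoic acid, so whole-cell benzoate 1,2-dioxygenase converts 1 into 2 and the carbocycle is the arene ring itself.
2. The C3 oxygen and a C6 leaving-group oxygen come from β-face singlet-oxygen addition to the C3=C4–C5=C6 diene of acetonide 6. C7 comes from LiAlH4 reduction of the carboxyl, followed by benzoylation.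
3. The two β-hydroxyls of diol 8 are told apart by sterics (O-6 sits next to quaternary C1). A base-induced rearrangement of endoperoxide 7 is avoided, because the substrate does not secure which bridgehead proton (H-3 or H-6) would be lost.
4. The oxirane is closed by O-1 displacing a 6β-mesylate with inversion (12 → 13). This is done while C3 is still a silyl ether, so that no enolisable β-alkoxy ketone meets base.
5. C3–OH (α, cis to O-2) is set last by oxidation and Luche reduction of epoxy enone 15. Ring order: arene carbocycle (dearomatised, step 1), dioxolane (temporary, step 2), peroxide bridge (temporary, step 5), oxirane (step 11).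

Key step: step 1

Remark: locants are those of the target (C1 quaternary ring carbon, C2–C6 round the ring, C7 the exocyclic carbon on C1); α is the ring face of O-1 and O-2, β the face of C7; 2 is assumed to be formed as a single enantiomer, as single-face delivery by the enzyme implies.

**Route**

Step 1
Reactants: 1 benzoic acid
Product: 2 (1S,2R)-1,2-dihydroxycyclohexa-3,5-diene-1-carboxylic acid
Conditions: Cupriavidus necator B9 (Ralstonia eutropha B9, cis-diol dehydrogenase-deficient) whole cells, D-fructose, KH2PO4/Na2HPO4-buffered mineral medium pH 7, air, 30 °C; then HCl to pH 3, EtOAc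
Reagents that add atoms: dioxygen, O=O
Why: The Rieske dioxygenase system passes two electrons from NADH through its reductase and [2Fe-2S] cluster to a mononuclear non-haem iron site, where dioxygen bound to divalent iron is reduced to a trivalent iron hydroperoxide (or the hydroxo-oxo species formed from it) that hands both oxygen atoms to the same face of the C1–C2 bond of carboxylate-bound benzoate. The reaction type is the known whole-cell ipso,ortho cis-dihydroxylation of benzoate by benzoate 1,2-dioxygenase, the arene counterpart of a syn-dihydroxylation of an alkene. No ring is closed: two C–O bonds form and the arene ring is carried over as the cyclohexa-3,5-diene. C1 (S) and C2 (R) are both set by the enzyme pocket, which fixes the carboxylate and so exposes one arene face and one ortho position, and the suprafacial delivery makes the two hydroxyls cis. The step needs ipso,ortho regioselectivity, a single enantiotopic face and survival of the diol; the achiral substrate offers no bias, so the first two rest on the active site, and the third on the missing cis-diol dehydrogenase of the B9 mutant, without which the diol would be oxidised further, with loss of CO2, to catechol.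

Step 2
Reactants: 2 (1S,2R)-1,2-dihydroxycyclohexa-3,5-diene-1-carboxylic acid
Product: 3 (1S,2R)-1,2-(isopropylidenedioxy)cyclohexa-3,5-diene-1-carboxylic acid
Conditions: Me2C(OMe)2, TsOH·H2O (cat.), acetone, rt
Reagents that add atoms: 2,2-dimethoxypropane, COC(C)(C)OC
Why: Acid-catalysed transacetalisation (acetonide formation) of the cis-1,2-diol should give the cis-fused dioxolane faster than the dienediol can dehydrate to a salicylate, and it touches neither C1 nor C2.

Step 3
Reactants: 3 (1S,2R)-1,2-(isopropylidenedioxy)cyclohexa-3,5-diene-1-carboxylic acid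
Product: 4 [1α,2α-(isopropylidenedioxy)cyclohexa-3,5-dien-1-yl]methanol
Conditions: LiAlH4, THF, 0 °C to rt; then H2O, aq. NaOH
Reagents that add atoms: none
Why: Hydride reduction of the carboxylic acid (through its carboxylate) by LiAlH4 should give the primary alcohol at C7, since the diene is not conjugated with C7 and the acetal is inert to hydride.

Step 4
Reactants: 4 [1α,2α-(isopropylidenedioxy)cyclohexa-3,5-dien-1-yl]methanol; 5 benzoyl chloride
Product: 6 [1α,2α-(isopropylidenedioxy)cyclohexa-3,5-dien-1-yl]methyl benzoate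
Conditions: BzCl, pyridine, DMAP (cat.), CH2Cl2, 0 °C to rt
Reagents that add atoms: benzoyl chloride, O=C(Cl)c1ccccc1
Why: DMAP-catalysed nucleophilic acyl substitution on the only hydroxyl, a primary alcohol, installs the O-7 benzoate under non-acidic conditions that spare the acetal.

Step 5
Reactants: 6 [1α,2α-(isopropylidenedioxy)cyclohexa-3,5-dien-1-yl]methyl benzoate
Product: 7 [3β,6β-epidioxy-1α,2α-(isopropylidenedioxy)cyclohex-4-en-1-yl]methyl benzoate
Conditions: O2, TPP (cat.), visible light, CH2Cl2, 0 °C
Reagents that add atoms: dioxygen, O=O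
Why: Singlet-oxygen [4+2] cycloaddition (photooxygenation) to the cisoid diene C3=C4–C5=C6 should take place on the β face, because the cis-fused dioxolane screens the α face, so the new C3–O and C6–O bonds are both β.

Step 6
Reactants: 7 [3β,6β-epidioxy-1α,2α-(isopropylidenedioxy)cyclohex-4-en-1-yl]methyl benzoate
Product: 8 [3β,6β-dihydroxy-1α,2α-(isopropylidenedioxy)cyclohex-4-en-1-yl]methyl benzoate
Conditions: Zn dust, AcOH, CH2Cl2, 0 °C to rt
Reagents that add atoms: none
Why: Reductive cleavage of the O–O bond by Zn/AcOH gives the cis-2-ene-1,4-diol with retention at C3 and C6, and under these non-basic conditions no bridgehead proton is removed.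

Step 7
Reactants: 8 [3β,6β-dihydroxy-1α,2α-(isopropylidenedioxy)cyclohex-4-en-1-yl]methyl benzoate
Product: 9 [3β-(tert-butyldiphenylsilyloxy)-6β-hydroxy-1α,2α-(isopropylidenedioxy)cyclohex-4-en-1-yl]methyl benzoate
Conditions: TBDPSCl (1.1 equiv), imidazole, DMF, 0 °C to rt
Reagents that add atoms: tert-butyl(chloro)diphenylsilane, CC(C)(C)[Si](Cl)(c1ccccc1)c1ccccc1
Why: Site-selective silylation should fall on O-3, because C3–OH is flanked by a CH whereas C6–OH is flanked by the fully substituted C1 and its cis C7 arm, which the bulky silyl chloride cannot easily pass.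

Step 8
Reactants: 9 [3β-(tert-butyldiphenylsilyloxy)-6β-hydroxy-1α,2α-(isopropylidenedioxy)cyclohex-4-en-1-yl]methyl benzoate
Product: 10 [3β-(tert-butyldiphenylsilyloxy)-1α,2α-(isopropylidenedioxy)-6β-(methanesulfonyloxy)cyclohex-4-en-1-yl]methyl benzoate
Conditions: Ms2O, Et3N, DMAP (cat.), CH2Cl2, 0 °C
Reagents that add atoms: methanesulfonic anhydride, CS(=O)(=O)OS(C)(=O)=O
Why: Sulfonylation of the one remaining hydroxyl proceeds with retention at C6, and the chloride-free anhydride prevents conversion of the allylic mesylate into an allylic chloride.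

Step 9
Reactants: 10 [3β-(tert-butyldiphenylsilyloxy)-1α,2α-(isopropylidenedioxy)-6β-(methanesulfonyloxy)cyclohex-4-en-1-yl]methyl benzoate
Product: 11 [3β-(tert-butyldiphenylsilyloxy)-1α,2α-dihydroxy-6β-(methanesulfonyloxy)cyclohex-4-en-1-yl]methyl benzoate
Conditions: TFA/H2O (9:1), 0 °C, short contact; toluene azeotrope
Reagents that add atoms: none
Why: Acid hydrolysis of the isopropylidene acetal frees O-1 and O-2, while the TBDPS ether tolerates cold aqueous TFA and the mesylate, flanked by two oxygen-bearing carbons, should ionise only slowly.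

Step 10
Reactants: 11 [3β-(tert-butyldiphenylsilyloxy)-1α,2α-dihydroxy-6β-(methanesulfonyloxy)cyclohex-4-en-1-yl]methyl benzoate; 5 benzoyl chloride
Product: 12 [2α-(benzoyloxy)-3β-(tert-butyldiphenylsilyloxy)-1α-hydroxy-6β-(methanesulfonyloxy)cyclohex-4-en-1-yl]methyl benzoate
Conditions: BzCl (1.2 equiv), pyridine, DMAP (cat.), CH2Cl2, 0 °C to rt
Reagents that add atoms: benzoyl chloride, O=C(Cl)c1ccccc1
Why: Selective acylation places the benzoate on the secondary O-2, since the tertiary O-1 hydroxyl does not react with BzCl under these mild conditions.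

Step 11
Reactants: 12 [2α-(benzoyloxy)-3β-(tert-butyldiphenylsilyloxy)-1α-hydroxy-6β-(methanesulfonyloxy)cyclohex-4-en-1-yl]methyl benzoate
Product: 13 [2α-(benzoyloxy)-3β-(tert-butyldiphenylsilyloxy)-1α,6α-epoxycyclohex-4-en-1-yl]methyl benzoate
Conditions: DBU, MeCN, rt
Reagents that add atoms: none
Why: Intramolecular Williamson etherification (3-exo-tet) by the α-oriented O-1 on C6, anti to the β-mesylate, inverts C6 and gives the α-oxirane; C6 has no sp3 β-hydrogen, so elimination cannot compete, and the non-nucleophilic base spares both benzoates.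

Step 12
Reactants: 13 [2α-(benzoyloxy)-3β-(tert-butyldiphenylsilyloxy)-1α,6α-epoxycyclohex-4-en-1-yl]methyl benzoate
Product: 14 [2α-(benzoyloxy)-1α,6α-epoxy-3β-hydroxycyclohex-4-en-1-yl]methyl benzoate
Conditions: TBAF/AcOH (1:1), THF, 0 °C to rt
Reagents that add atoms: none
Why: Fluoride desilylation buffered with AcOH frees the allylic 3β-hydroxyl without alkoxide-driven benzoate migration or opening of the vinyl oxirane.

Step 13
Reactants: 14 [2α-(benzoyloxy)-1α,6α-epoxy-3β-hydroxycyclohex-4-en-1-yl]methyl benzoate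
Product: 15 [2α-(benzoyloxy)-1α,6α-epoxy-3-oxocyclohex-4-en-1-yl]methyl benzoate
Conditions: Dess–Martin periodinane, NaHCO3, CH2Cl2, 0 °C; crude product used directly
Reagents that add atoms: none
Why: Dess–Martin oxidation of the secondary allylic alcohol under bicarbonate buffer removes the wrongly configured C3 centre and gives the epoxy enone, which is prone to enolisation at C2 and is therefore carried on at once.

Step 14
Reactants: 15 [2α-(benzoyloxy)-1α,6α-epoxy-3-oxocyclohex-4-en-1-yl]methyl benzoate
Product: 16 [(1S,2R,3R,6S)-2-(benzoyloxy)-3-hydroxy-7-oxabicyclo[4.1.0]hept-4-en-1-yl]methyl benzoate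
Conditions: NaBH4, CeCl3·7H2O, MeOH, −78 °C; then aq. NH4Cl
Reagents that add atoms: none
Why: Luche 1,2-reduction of the enone should deliver hydride to C3 from the β face, anti to the α-oriented C2 benzoate and oxirane oxygen (C7 lies near the ring plane and leaves the β face open), giving the 3α-hydroxyl (3R) cis to O-2, and the cold, non-basic medium should prevent acyl migration.

**Compound list**

1 | benzoic acid | OC(=O)c1ccccc1 | starting material
2 | (1S,2R)-1,2-dihydroxycyclohexa-3,5-diene-1-carboxylic acid | OC(=O)[C@]1(O)C=CC=C[C@H]1O | intermediate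
3 | (1S,2R)-1,2-(isopropylidenedioxy)cyclohexa-3,5-diene-1-carboxylic acid (dioxolane α, CO2H β) | OC(=O)[C@]1(OC(C)(C)O2)C=CC=C[C@H]12 | intermediate
4 | [1α,2α-(isopropylidenedioxy)cyclohexa-3,5-dien-1-yl]methanol | OC[C@]1(OC(C)(C)O2)C=CC=C[C@H]12 | intermediate
5 | benzoyl chloride | O=C(Cl)c1ccccc1 | starting material
6 | [1α,2α-(isopropylidenedioxy)cyclohexa-3,5-dien-1-yl]methyl benzoate | O=C(OC[C@]1(OC(C)(C)O2)C=CC=C[C@H]12)c1ccccc1 | intermediate
7 | [3β,6β-epidioxy-1α,2α-(isopropylidenedioxy)cyclohex-4-en-1-yl]methyl benzoate (peroxide bridge anti to the dioxolane) | O=C(c1ccccc1)OC[C@@]12OC(C)(C)O[C@@H]1[C@H]1OO[C@@H]2C=C1 | intermediate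
8 | [3β,6β-dihydroxy-1α,2α-(isopropylidenedioxy)cyclohex-4-en-1-yl]methyl benzoate | O=C(c1ccccc1)OC[C@@]12OC(C)(C)O[C@@H]1[C@@H](O)C=C[C@H]2O | intermediate
9 | [3β-(tert-butyldiphenylsilyloxy)-6β-hydroxy-1α,2α-(isopropylidenedioxy)cyclohex-4-en-1-yl]methyl benzoate | O=C(c1ccccc1)OC[C@@]12OC(C)(C)O[C@@H]1[C@@H](O[Si](c1ccccc1)(c1ccccc1)C(C)(C)C)C=C[C@H]2O | intermediate
10 | [3β-(tert-butyldiphenylsilyloxy)-1α,2α-(isopropylidenedioxy)-6β-(methanesulfonyloxy)cyclohex-4-en-1-yl]methyl benzoate | O=C(c1ccccc1)OC[C@@]12OC(C)(C)O[C@@H]1[C@@H](O[Si](c1ccccc1)(c1ccccc1)C(C)(C)C)C=C[C@H]2OS(C)(=O)=O | intermediate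
11 | [3β-(tert-butyldiphenylsilyloxy)-1α,2α-dihydroxy-6β-(methanesulfonyloxy)cyclohex-4-en-1-yl]methyl benzoate | O=C(c1ccccc1)OC[C@@]1(O)[C@H](O)[C@@H](O[Si](c2ccccc2)(c2ccccc2)C(C)(C)C)C=C[C@H]1OS(C)(=O)=O | intermediate
12 | [2α-(benzoyloxy)-3β-(tert-butyldiphenylsilyloxy)-1α-hydroxy-6β-(methanesulfonyloxy)cyclohex-4-en-1-yl]methyl benzoate | O=C(c1ccccc1)OC[C@@]1(O)[C@H](OC(=O)c2ccccc2)[C@@H](O[Si](c2ccccc2)(c2ccccc2)C(C)(C)C)C=C[C@H]1OS(C)(=O)=O | intermediate
13 | [2α-(benzoyloxy)-3β-(tert-butyldiphenylsilyloxy)-1α,6α-epoxycyclohex-4-en-1-yl]methyl benzoate | O=C(OC[C@]12O[C@H]1C=C[C@H](O[Si](c1ccccc1)(c1ccccc1)C(C)(C)C)[C@H]2OC(=O)c1ccccc1)c1ccccc1 | intermediate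
14 | [2α-(benzoyloxy)-1α,6α-epoxy-3β-hydroxycyclohex-4-en-1-yl]methyl benzoate (C3 epimer of the target) | O=C(OC[C@]12O[C@H]1C=C[C@H](O)[C@H]2OC(=O)c1ccccc1)c1ccccc1 | intermediate
15 | [2α-(benzoyloxy)-1α,6α-epoxy-3-oxocyclohex-4-en-1-yl]methyl benzoate | O=C(OC[C@]12O[C@H]1C=CC(=O)[C@H]2OC(=O)c1ccccc1)c1ccccc1 | intermediate
16 | [(1S,2R,3R,6S)-2-(benzoyloxy)-3-hydroxy-7-oxabicyclo[4.1.0]hept-4-en-1-yl]methyl benzoate (oxirane O, O-2 and O-3 all α; C7 β) | O=C(OC[C@]12O[C@H]1C=C[C@@H](O)[C@H]2OC(=O)c1ccccc1)c1ccccc1 | target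

**Step count**

Total step count: 14. Longest linear sequence: 14 steps (1 to 16); benzoyl chloride 5 enters in steps 4 and 10.

**Steps most likely to fail**

Step 7. The silyl chloride may discriminate poorly between O-3 and O-6, giving mixtures of regioisomers or bis-silylation. The fallback sets out from 4 and returns at 9, using the free C7 hydroxyl as a tether. Photooxygenation of 4 (O2, TPP, light) should give the β-endoperoxide alcohol F1, and Zn/AcOH the 3β,6β,7-triol F2. With tBu2Si(OTf)2 and 2,6-lutidine, only the 1,3-related pair O-6/O-7 can be bridged, giving the 6,7-O-di-tert-butylsilylene acetal F3. TBDPSCl/imidazole then silylates the single free hydroxyl to give the 3β-TBDPS ether F4. Buffered HF·pyridine at 0 °C removes the strained silylene but not the TBDPS ether, giving the 6β,7-diol F5. BzCl with 2,4,6-collidine at −40 °C acylates the primary O-7, which gives 9.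

Step 14. Hydride may be delivered to C3 of 15 with poor facial selectivity, and 15 may aromatise by enolisation at C2 before it is reduced. The fallback sets out from 14 and returns at 16 without passing through the ketone. Mitsunobu inversion of the 3β-alcohol with chloroacetic acid (PPh3, DIAD, toluene, 0 °C) should give the 3α-chloroacetate F9. Thiourea/NaHCO3 in EtOH then removes the chloroacetyl group in the presence of both benzoates.

Step 9. The allylic mesylate may be lost by ionisation or solvolysis in aqueous TFA while the acetal is hydrolysed. The fallback sets out from 9 and returns at 12, so that the strong acid is used before the mesylate exists. TFA/H2O on 9 should give the 1α,2α,6β-triol F6. PhC(OMe)3 with PPTS bridges the cis pair O-1/O-2 (O-6 is trans to O-1 and cannot take part), giving the cyclic methyl orthobenzoate F7. Ms2O/Et3N converts it into its 6β-mesylate F8. Aqueous AcOH at rt opens the orthoester to the hydroxy benzoate 12. Any tertiary O-1 benzoate formed alongside should migrate to O-2 under the DBU of step 11 before the oxirane closes.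

**Further compounds**

F1 | step 7 | [3β,6β-epidioxy-1α,2α-(isopropylidenedioxy)cyclohex-4-en-1-yl]methanol | OC[C@@]12OC(C)(C)O[C@@H]1[C@H]1OO[C@@H]2C=C1
F2 | step 7 | 3β,6β-dihydroxy-1-(hydroxymethyl)-1α,2α-(isopropylidenedioxy)cyclohex-4-ene | OC[C@@]12OC(C)(C)O[C@@H]1[C@@H](O)C=C[C@H]2O
F3 | step 7 | 6,7-O-di-tert-butylsilylene acetal of F2 (3β-OH free) | CC(C)(C)[Si]1(C(C)(C)C)OC[C@@]23OC(C)(C)O[C@@H]2[C@@H](O)C=C[C@H]3O1
F4 | step 7 | 3β-TBDPS ether of F3 | CC(C)(C)[Si]1(C(C)(C)C)OC[C@@]23OC(C)(C)O[C@@H]2[C@@H](O[Si](c2ccccc2)(c2ccccc2)C(C)(C)C)C=C[C@H]3O1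
F5 | step 7 | 3β-(tert-butyldiphenylsilyloxy)-6β-hydroxy-1-(hydroxymethyl)-1α,2α-(isopropylidenedioxy)cyclohex-4-ene | OC[C@@]12OC(C)(C)O[C@@H]1[C@@H](O[Si](c1ccccc1)(c1ccccc1)C(C)(C)C)C=C[C@H]2O
F6 | step 9 | [3β-(tert-butyldiphenylsilyloxy)-1α,2α,6β-trihydroxycyclohex-4-en-1-yl]methyl benzoate | O=C(c1ccccc1)OC[C@@]1(O)[C@H](O)[C@@H](O[Si](c2ccccc2)(c2ccccc2)C(C)(C)C)C=C[C@H]1O
F7 | step 9 | O-1,O-2 cyclic methyl orthobenzoate of F6 (6β-OH free; mixture at the orthoester carbon) | O=C(c1ccccc1)OC[C@@]12OC(OC)(c3ccccc3)O[C@@H]1[C@@H](O[Si](c1ccccc1)(c1ccccc1)C(C)(C)C)C=C[C@H]2O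
F8 | step 9 | 6β-mesylate of F7 | O=C(c1ccccc1)OC[C@@]12OC(OC)(c3ccccc3)O[C@@H]1[C@@H](O[Si](c1ccccc1)(c1ccccc1)C(C)(C)C)C=C[C@H]2OS(C)(=O)=O
F9 | step 14 | [2α-(benzoyloxy)-3α-(chloroacetoxy)-1α,6α-epoxycyclohex-4-en-1-yl]methyl benzoate | O=C(OC[C@]12O[C@H]1C=C[C@@H](OC(=O)CCl)[C@H]2OC(=O)c1ccccc1)c1ccccc1
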